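**Retrosynthetic overview**
1. Target ⇒ removal of two silyl ethers (last step) ⇒ acyl–O disconnection at O-3, giving an α'-hydroxy enone and (E)-4-silyloxy-2-methylbut-2-enoic acid (Wittig reaction of a C3 ylide and a C2 aldehyde).
2. C3–O ⇒ enolate hydroxylation anti to the isopropyl group. C7–O ⇒ allylic bromination and hydrolysis of the enone methyl group.
3. Key disconnection, C5–O(propanoyl) ⇒ propanoic acid + deconjugated carvotanacetone. This is a selenium-catalysed oxidative allylic acyloxylation, new on this substrate class, and its anti addition puts O-5 cis to the isopropyl group.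
4. Carvotanacetone ⇒ (S)-(+)-carvone by selective hydrogenation. C-4 comes from the chiral pool and controls first C-5, then C-3.
5. Rings: the only ring (six-membered) is bought with carvone. No ring is formed.

Locants (p-menthane numbering of the target): C-1 bears C-7H2OH, C-2 is C=O, C-3 carries the O-acyl group, C-4 the isopropyl group, C-5 the O-propanoyl group, C-6 is =CH.
Assumption: commercial (S)-(+)-carvone of at least 98% ee is used; its stereocentre becomes C-4 of the target.

**Step 1**
Reactants: 1 (S)-(+)-carvone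
Product: 2 (S)-carvotanacetone [(5S)-2-methyl-5-(propan-2-yl)cyclohex-2-en-1-one]
Conditions: H2 (1 atm), RhCl(PPh3)3 (1 mol %), toluene, 25 °C
Reagents that add atoms: none
Why: Homogeneous hydrogenation with RhCl(PPh3)3 reduces the unhindered 1,1-disubstituted alkene much faster than the trisubstituted conjugated one, and C-4 is untouched.

**Step 2**
Reactants: 2 (S)-carvotanacetone
Product: 6 (1R,6S)-3-methyl-4-oxo-6-(propan-2-yl)cyclohex-2-en-1-yl propanoate, via potassium dienolate 3 (not isolated), via deconjugated enone 4 (not isolated), via acyloxy selenide 5 (not isolated)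
Conditions: KOt-Bu (1.5 equiv), t-BuOH, 25 °C; inverse quench into EtCO2H (20 equiv)/MeCN, 0 °C; then (PhSe)2 (10 mol %), 2,4,6-tris(4-methoxyphenyl)pyrylium tetrafluoroborate (5 mol %), air, 465 nm LED, 25 °C
Reagents that add atoms: propanoic acid, CCC(=O)O
Why: Proposed new method: the extended dienolate 3 is protonated kinetically at C-1 (deconjugative protonation) to give 4, whose isolated C5=C6 bond is the only nucleophilic alkene; PhSe+ (from (PhSe)2, the photoexcited pyrylium salt and O2) bridges it on the face anti to the C-4 isopropyl group, and with that group pseudo-equatorial the chair-like trans-diaxial opening of the seleniranium ion is possible only by attack of propanoic acid at C-5 from the isopropyl face, giving 5; oxidation of its selenium turns the axial C6–Se bond into a leaving group that departs with the antiperiplanar, ketone-acidified H-1, so the C5–O bond ends up cis to the isopropyl group, the alkene returns to conjugation, the catalyst is released and the electron-poor product resists further attack; closest known reaction type: dual selenium π-acid/photoredox aerobic allylic esterification of open-chain β,γ-unsaturated esters and nitriles with carboxylic acids, not yet shown on a cyclic β,γ-enone or used to set a ring stereocentre.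

**Step 3**
Reactants: 6 (1R,6S)-3-methyl-4-oxo-6-(propan-2-yl)cyclohex-2-en-1-yl propanoate
Product: 8 (1R,6S)-3-(hydroxymethyl)-4-oxo-6-(propan-2-yl)cyclohex-2-en-1-yl propanoate, via allylic bromide 7 (not isolated)
Conditions: NBS (1.05 equiv), AIBN (5 mol %), PhCF3, 80 °C; filter, concentrate; Ag2CO3 (0.6 equiv), acetone/H2O 4:1, 25 °C, dark
Reagents that add atoms: water, O
Why: Wohl–Ziegler bromination followed by silver-assisted hydrolysis: H-5 is pseudo-equatorial (poor overlap with the π bond) and deactivated by the acyloxy group, so the C-7 methyl holds the only well-aligned allylic C–H bonds, water then attacks the unhindered primary end of 7, and no stereocentre is touched.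

**Step 4**
Reactants: 8 (1R,6S)-3-(hydroxymethyl)-4-oxo-6-(propan-2-yl)cyclohex-2-en-1-yl propanoate
Product: 9 (1R,6S)-3-({[tert-butyl(dimethyl)silyl]oxy}methyl)-4-oxo-6-(propan-2-yl)cyclohex-2-en-1-yl propanoate
Conditions: TBSCl, imidazole, CH2Cl2, 0 °C to 25 °C
Reagents that add atoms: tert-butyl(chloro)dimethylsilane, CC(C)(C)[Si](C)(C)Cl
Why: Standard imidazole-promoted silylation of the only free, primary hydroxyl group.

**Step 5**
Reactants: 9 (1R,6S)-3-({[tert-butyl(dimethyl)silyl]oxy}methyl)-4-oxo-6-(propan-2-yl)cyclohex-2-en-1-yl propanoate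
Product: 11 (1S,5R,6R)-3-({[tert-butyl(dimethyl)silyl]oxy}methyl)-5-hydroxy-4-oxo-6-(propan-2-yl)cyclohex-2-en-1-yl propanoate, via lithium enolate 10 (not isolated)
Conditions: LiN(SiMe3)2 (1.1 equiv), THF, −78 °C; 2-(benzenesulfonyl)-3-phenyloxaziridine, −78 °C; AcOH quench
Reagents that add atoms: 2-(benzenesulfonyl)-3-phenyloxaziridine, O=S(=O)(c1ccccc1)N1OC1c1ccccc1
Why: Davis enolate hydroxylation: C-1 has no hydrogen, so only C-3 is deprotonated, and the oxaziridine approaches the flat cross-conjugated enolate from the face opposite both the isopropyl group and the pseudo-axial 5-propanoate, which sets O-3 trans to both.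

**Step 6**
Reactants: 12 ethyl 2-(triphenyl-λ5-phosphanylidene)propanoate; 13 {[tert-butyl(dimethyl)silyl]oxy}acetaldehyde
Product: 14 ethyl (2E)-4-{[tert-butyl(dimethyl)silyl]oxy}-2-methylbut-2-enoate
Conditions: CH2Cl2, 25 °C
Reagents that add atoms: none
Why: Wittig olefination with a stabilised, α-branched ylide gives the (E)-trisubstituted enoate with high selectivity.

**Step 7**
Reactants: 14 ethyl (2E)-4-{[tert-butyl(dimethyl)silyl]oxy}-2-methylbut-2-enoate
Product: 16 (2E)-4-{[tert-butyl(dimethyl)silyl]oxy}-2-methylbut-2-enoic acid, via lithium carboxylate 15 (not isolated)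
Conditions: LiOH, THF/MeOH/H2O, 25 °C; 1 M HCl to pH 4, 0 °C
Reagents that add atoms: lithium hydroxide, [Li+].[OH-]
Why: Saponification of an ethyl ester; the primary silyl ether and the alkene geometry survive mild base and a brief pH 4 work-up.

**Step 8**
Reactants: 11 (1S,5R,6R)-3-({[tert-butyl(dimethyl)silyl]oxy}methyl)-5-hydroxy-4-oxo-6-(propan-2-yl)cyclohex-2-en-1-yl propanoate; 16 (2E)-4-{[tert-butyl(dimethyl)silyl]oxy}-2-methylbut-2-enoic acid
Product: 17 (1R,5S,6S)-3-({[tert-butyl(dimethyl)silyl]oxy}methyl)-2-oxo-5-(propanoyloxy)-6-(propan-2-yl)cyclohex-3-en-1-yl (2E)-4-{[tert-butyl(dimethyl)silyl]oxy}-2-methylbut-2-enoate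
Conditions: DCC, DMAP (20 mol %), CH2Cl2, 0 °C to 25 °C
Reagents that add atoms: none
Why: Steglich esterification acylates the only free hydroxyl group; the C3–O bond is not broken, so C-3 keeps its configuration.

**Step 9**
Reactants: 17 bis-silyl ether of the target
Product: 18 (1R,5S,6S)-3-(hydroxymethyl)-2-oxo-5-(propanoyloxy)-6-(propan-2-yl)cyclohex-3-en-1-yl (2E)-4-hydroxy-2-methylbut-2-enoate (target)
Conditions: HF·pyridine, THF/pyridine, 0 °C to 25 °C
Reagents that add atoms: none
Why: Buffered fluoride desilylation cleaves both primary silyl ethers without touching the three carbonyl groups or the epimerisable C-3.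

**Compound list**
1 | (S)-(+)-carvone, (5S)-2-methyl-5-(prop-1-en-2-yl)cyclohex-2-en-1-one | CC1=CC[C@@H](CC1=O)C(C)=C | starting material
2 | (S)-carvotanacetone, (5S)-2-methyl-5-(propan-2-yl)cyclohex-2-en-1-one | CC1=CC[C@@H](CC1=O)C(C)C | intermediate
3 | potassium (5S)-2-methyl-5-(propan-2-yl)cyclohexa-1,3-dien-1-olate | CC1=C([O-])C[C@H](C=C1)C(C)C.[K+] | intermediate
4 | (5S)-2-methyl-5-(propan-2-yl)cyclohex-3-en-1-one (C-2 epimers) | CC1C(=O)C[C@H](C=C1)C(C)C | intermediate
5 | (1R,2R,6S)-3-methyl-4-oxo-2-(phenylselanyl)-6-(propan-2-yl)cyclohexyl propanoate (O and Se trans-diaxial, O cis to isopropyl, C-3 epimers) | CCC(=O)O[C@H]1[C@H]([Se]c2ccccc2)C(C)C(=O)C[C@H]1C(C)C | intermediate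
6 | (1R,6S)-3-methyl-4-oxo-6-(propan-2-yl)cyclohex-2-en-1-yl propanoate (5-O cis to isopropyl) | CCC(=O)O[C@H]1C=C(C)C(=O)C[C@H]1C(C)C | intermediate
7 | (1R,6S)-3-(bromomethyl)-4-oxo-6-(propan-2-yl)cyclohex-2-en-1-yl propanoate | CCC(=O)O[C@H]1C=C(CBr)C(=O)C[C@H]1C(C)C | intermediate
8 | (1R,6S)-3-(hydroxymethyl)-4-oxo-6-(propan-2-yl)cyclohex-2-en-1-yl propanoate | CCC(=O)O[C@H]1C=C(CO)C(=O)C[C@H]1C(C)C | intermediate
9 | (1R,6S)-3-({[tert-butyl(dimethyl)silyl]oxy}methyl)-4-oxo-6-(propan-2-yl)cyclohex-2-en-1-yl propanoate | CCC(=O)O[C@H]1C=C(CO[Si](C)(C)C(C)(C)C)C(=O)C[C@H]1C(C)C | intermediate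
10 | lithium cross-conjugated enolate of 9 (O− on C-2, C2=C3) | CCC(=O)O[C@H]1C=C(CO[Si](C)(C)C(C)(C)C)C([O-])=C[C@H]1C(C)C.[Li+] | intermediate
11 | (1S,5R,6R)-3-({[tert-butyl(dimethyl)silyl]oxy}methyl)-5-hydroxy-4-oxo-6-(propan-2-yl)cyclohex-2-en-1-yl propanoate (3-OH trans to isopropyl and to 5-O) | CCC(=O)O[C@H]1C=C(CO[Si](C)(C)C(C)(C)C)C(=O)[C@H](O)[C@H]1C(C)C | intermediate
12 | ethyl 2-(triphenyl-λ5-phosphanylidene)propanoate | CCOC(=O)C(C)=P(c1ccccc1)(c1ccccc1)c1ccccc1 | starting material
13 | {[tert-butyl(dimethyl)silyl]oxy}acetaldehyde | O=CCO[Si](C)(C)C(C)(C)C | starting material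
14 | ethyl (2E)-4-{[tert-butyl(dimethyl)silyl]oxy}-2-methylbut-2-enoate | CCOC(=O)/C(C)=C/CO[Si](C)(C)C(C)(C)C | intermediate
15 | lithium (2E)-4-{[tert-butyl(dimethyl)silyl]oxy}-2-methylbut-2-enoate | [Li+].[O-]C(=O)/C(C)=C/CO[Si](C)(C)C(C)(C)C | intermediate
16 | (2E)-4-{[tert-butyl(dimethyl)silyl]oxy}-2-methylbut-2-enoic acid | OC(=O)/C(C)=C/CO[Si](C)(C)C(C)(C)C | intermediate
17 | (1R,5S,6S)-3-({[tert-butyl(dimethyl)silyl]oxy}methyl)-2-oxo-5-(propanoyloxy)-6-(propan-2-yl)cyclohex-3-en-1-yl (2E)-4-{[tert-butyl(dimethyl)silyl]oxy}-2-methylbut-2-enoate | CCC(=O)O[C@H]1C=C(CO[Si](C)(C)C(C)(C)C)C(=O)[C@H](OC(=O)/C(C)=C/CO[Si](C)(C)C(C)(C)C)[C@H]1C(C)C | intermediate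
18 | (1R,5S,6S)-3-(hydroxymethyl)-2-oxo-5-(propanoyloxy)-6-(propan-2-yl)cyclohex-3-en-1-yl (2E)-4-hydroxy-2-methylbut-2-enoate | CCC(=O)O[C@H]1C=C(CO)C(=O)[C@H](OC(=O)/C(C)=C/CO)[C@H]1C(C)C | target

**Step count**
Total steps: 9. Longest linear sequence: 7 (steps 1, 2, 3, 4, 5, 8, 9).

**Steps most likely to fail**

Step 2 (the proposed new step). Three things could go wrong:
- 4 may drift back to 2 in the buffered acid before selenium engages it.
- Opening at C-6 may compete with opening at C-5.
- α-Selenenylation of the ketone may compete with attack on the alkene.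

The fallback uses known chemistry, sets out from 2 and comes back at 6. Compound 2 is deconjugated with KOt-Bu/t-BuOH and quenched with aqueous acetic acid. Crude 4 is epoxidised with m-CPBA (NaHCO3, CH2Cl2, 0 °C) on the face anti to the isopropyl group, giving the β,γ-epoxy ketone F1. Et3N (CH2Cl2, 25 °C) opens it by β-elimination to the trans-γ-hydroxy enone F2. Mitsunobu esterification with propanoic acid (PPh3, DIAD, toluene, 0 °C to 25 °C) inverts C-5 and gives 6.

Step 3. Radical bromination may also hit H-5 or C-3, and 7 may lose HBr towards a phenol. The fallback sets out from 6 and comes back at 8.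
- Ketalisation with 1,2-bis(trimethylsilyloxy)ethane and catalytic Me3SiOTf (CH2Cl2, −78 °C) gives, without moving the double bond, the dioxolane F3.
- The alkene of F3 is no longer electron-poor and C-2 carries no hydrogen, so SeO2 (cat.)/t-BuOOH allylic hydroxylation (ene then [2,3] shift) can only reach the C-7 methyl, giving the hydroxymethyl dioxolane F4.
- PPTS in wet acetone removes the ketal and gives 8.

Step 5. The enolate may equilibrate to the extended dienolate, which would expel the silanolate and aromatise, and the sulfonimine by-product can trap the enolate. The fallback avoids a free enolate, sets out from 9 and comes back at 11. Me3SiOTf/Et3N (CH2Cl2, 0 °C) gives the cross-conjugated trimethylsilyl dienol ether F5. Rubottom oxidation with dimethyldioxirane (acetone/CH2Cl2, −40 °C) epoxidises the enol ether bond anti to the isopropyl group. Work-up with aqueous citric acid removes the trimethylsilyl group and gives 11.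

**Further compounds**
F1 | step 2 | (1R,5S,6S)-2-methyl-5-(propan-2-yl)-7-oxabicyclo[4.1.0]heptan-3-one (epoxide trans to isopropyl, C-2 epimers) | CC1C(=O)C[C@@H](C(C)C)[C@@H]2O[C@H]12
F2 | step 2 | (4S,5S)-4-hydroxy-2-methyl-5-(propan-2-yl)cyclohex-2-en-1-one | O[C@@H]1C=C(C)C(=O)C[C@H]1C(C)C
F3 | step 3 | (8R,9S)-6-methyl-9-(propan-2-yl)-1,4-dioxaspiro[4.5]dec-6-en-8-yl propanoate | CCC(=O)O[C@H]1C=C(C)C2(OCCO2)C[C@H]1C(C)C
F4 | step 3 | (8R,9S)-6-(hydroxymethyl)-9-(propan-2-yl)-1,4-dioxaspiro[4.5]dec-6-en-8-yl propanoate | CCC(=O)O[C@H]1C=C(CO)C2(OCCO2)C[C@H]1C(C)C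
F5 | step 5 | trimethylsilyl dienol ether of 9 (Me3SiO on C-2, C2=C3, stereocentres as in 9) | CCC(=O)O[C@H]1C=C(CO[Si](C)(C)C(C)(C)C)C(O[Si](C)(C)C)=C[C@H]1C(C)C
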